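**Retrosynthetic overview**

1. Target 27 ⇐ esterification of 3β-alcohol 25 ⇐ hydride reduction of 3-ketone 24 ⇐ ring A closed by a carbonyl-ene reaction of aldehyde 22 (C3–C4 bond; this one event creates the C4 gem-dimethyl carbon and the C5=C6 alkene).
2. 22 ⇐ lactone 13: C1 is extended by C2–C3 (lactol Wittig, hydrogenation), the freed C11–OH is etherified with umbelliferone (Mitsunobu), and the allylsilane is protodesilylated to the C8=C12 methylene.
3. Key disconnection: 13 ⇐ dienol 6 + allenic ester 10 by a template-tethered Diels–Alder/lactonisation that makes C5–C6 and C9–C10 (ring B) together with the C1–O–C11 lactone.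
4. Enabling feature: in ring B, the CH2O group (C11) on C9 and C1 on the quaternary C10 are cis, so they can be tied as a five-membered lactone C10–C1(=O)–O–C11–C9; C5 is sp2 and flanked by the gem-dimethyl carbon C4, which maps onto the allene C10=C5=C4Me2 of the dienophile.
5. Ring order: ring B plus the temporary lactone (step 5), then ring A (step 11); 6 comes from propargyl alcohol in three steps and 10 from a stabilised ylide in one step; drimane numbering is used (C11 = OCH2 on C9, C12 = methylene carbon on C8).

Key step: step 5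

Remark: the BINOL enantiomer used for the template in step 5 is the one that induces the (C9, C10) configuration drawn.

**Route**

Step 1
Reactants: 1 prop-2-yn-1-ol; 2 bromoethene
Product: 3 pent-4-en-2-yn-1-ol
Conditions: PdCl2(PPh3)2 (2 mol %), CuI (4 mol %), iPr2NH, THF, 0 °C → rt
Reagents that add atoms: none
Why: Sonogashira coupling of the terminal alkyne with the vinyl bromide tolerates the free hydroxyl group and creates no stereo element.

Step 2
Reactants: 3 pent-4-en-2-yn-1-ol
Product: 5 (2Z)-3-iodopenta-2,4-dien-1-ol, via cyclic alkenylalanate 4 (not isolated)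
Conditions: NaAlH2(OCH2CH2OCH3)2 (1.5 equiv), Et2O, 0 °C; then I2, THF, −78 °C
Reagents that add atoms: iodine, II
Why: alkoxide-directed trans-hydroalumination of the propargylic alcohol places aluminium on C3 in the five-membered alanate 4, and iodinolysis with retention should give the (Z)-3-iodo allylic alcohol (the classical hydroalumination–iodination route to trisubstituted alkenes), which fixes the geometry of the later C8=C9 diene bond.

Step 3
Reactants: 5 (2Z)-3-iodopenta-2,4-dien-1-ol
Product: 6 (2Z)-3-[(trimethylsilyl)methyl]penta-2,4-dien-1-ol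
Conditions: Me3SiCH2MgCl (2.2 equiv), Pd(PPh3)4 (5 mol %), THF, 0 °C → rt
Reagents that add atoms: [(trimethylsilyl)methyl]magnesium chloride, C[Si](C)(C)C[Mg]Cl
Why: Kumada–Corriu coupling of an alkenyl iodide with the silylmethyl Grignard reagent proceeds with retention of alkene geometry and is a standard allylsilane synthesis, the first equivalent of the reagent only deprotonating the hydroxyl group.

Step 4
Reactants: 7 ethyl 2-(triphenyl-λ5-phosphanylidene)propanoate; 8 2-methylpropanoyl chloride
Product: 10 ethyl 2,4-dimethylpenta-2,3-dienoate, via dimethylketene 9 (not isolated)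
Conditions: Et3N (1.1 equiv), CH2Cl2, 0 °C → rt
Reagents that add atoms: none
Why: Wittig reaction of the stabilised ylide with dimethylketene 9, generated in the flask from the acid chloride and Et3N, is the standard ketene–ylide synthesis of allenic esters, and the allene is achiral because C4 carries two identical methyl groups.

Step 5
Reactants: 6 (2Z)-3-[(trimethylsilyl)methyl]penta-2,4-dien-1-ol; 10 ethyl 2,4-dimethylpenta-2,3-dienoate
Product: 13 (3aS,7aR)-7a-methyl-7-(propan-2-ylidene)-4-[(trimethylsilyl)methyl]-3a,6,7,7a-tetrahydro-2-benzofuran-1(3H)-one, via bromomagnesium alkoxide 11 (not isolated), via cycloadduct alkoxide 12 (not isolated)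
Conditions: MeMgBr (1.0 equiv), Me2Zn and the appropriate BINOL enantiomer (20 mol % each, premixed), CH2Cl2, 0 °C → rt; aq. NH4Cl
Reagents that add atoms: none
Why: Proposed new method: the bromomagnesium alkoxide 11 and the ester carbonyl of 10 are held on one chiral BINOL-bridged zinc/magnesium template, so that the electron-rich 2-(silylmethyl)diene C6=C7–C8=C9 adds to the Lewis-acid-activated conjugated C10=C5 bond of the allene in a concerted, asynchronous [4+2] cycloaddition that behaves as an intramolecular reaction, after which the alkoxide of 12 attacks the neighbouring ester and releases ethanol. The closest known reaction type is the Lewis-acid-templated (self-assembled) enantioselective Diels–Alder reaction of 2,4-dienols with methyl acrylate, which gives cis-fused bicyclic γ-lactones with the same regiochemistry; its extension to a tetrasubstituted allenic ester, a class known to react thermally as a dienophile at its conjugated double bond, is what is proposed. Ring B is closed by the [4+2] cycloaddition (bonds C5–C6 and C9–C10) and the lactone ring by 5-exo-trig acyl substitution. C9 and C10 are created together: their relative configuration (C11 cis to C1 and therefore trans to the C10 methyl group) is dictated by the template and the cis-fused five-membered lactone, and their absolute configuration by the BINOL ligand, which exposes one face of the bound allenoate. The step needs regioselectivity (C9 to the α-carbon C10, against the electronic "para" preference of the C8 silylmethyl group), which the O–metal–O=C tether secures, and site selectivity for the conjugated rather than the distal allene bond, which follows from the larger LUMO coefficient at C10=C5, so that the distal C5=C4 bond survives as the isopropylidene group needed in step 11. No other stereocentre arises because C5 stays sp2.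

Step 6
Reactants: 13 (3aS,7aR)-lactone
Product: 14 (3aS,7aR)-7a-methyl-7-(propan-2-ylidene)-4-[(trimethylsilyl)methyl]-1,3,3a,6,7,7a-hexahydro-2-benzofuran-1-ol (both C1 epimers)
Conditions: iBu2AlH (1.1 equiv), toluene, −78 °C; aq. potassium sodium tartrate
Reagents that add atoms: none
Why: low-temperature iBu2AlH reduction of a γ-lactone stops at the lactol oxidation level (the hindered, neopentyl-type carbonyl further disfavours over-reduction), and C9 and C10 are not touched.

Step 7
Reactants: 14 lactol; 15 (1,3-dioxolan-2-ylmethyl)triphenylphosphonium bromide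
Product: 18 {(1S,6R)-6-[2-(1,3-dioxolan-2-yl)ethenyl]-6-methyl-5-(propan-2-ylidene)-2-[(trimethylsilyl)methyl]cyclohex-2-en-1-yl}methanol (Z and E isomers), via phosphorus ylide 16 (not isolated), via hydroxy aldehyde 17 (not isolated)
Conditions: KOtBu (2.2 equiv), THF, 0 °C → rt
Reagents that add atoms: none
Why: Wittig olefination of the lactol, which reacts through its ring-opened form 17, with ylide 16 adds C2 and C3 (C3 masked as a dioxolane) and frees the C11 hydroxyl group, the alkene geometry being irrelevant because the bond is hydrogenated in step 8.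

Step 8
Reactants: 18 alkenyl acetal
Product: 19 {(1S,6R)-6-[2-(1,3-dioxolan-2-yl)ethyl]-6-methyl-5-(propan-2-ylidene)-2-[(trimethylsilyl)methyl]cyclohex-2-en-1-yl}methanol
Conditions: H2 (1 atm), RhCl(PPh3)3 (5 mol %), benzene/EtOH, rt
Reagents that add atoms: none
Why: homogeneous hydrogenation with RhCl(PPh3)3 should reduce the 1,2-disubstituted C1=C2 alkene much faster than the trisubstituted allylsilane and the tetrasubstituted isopropylidene alkenes (steric discrimination typical of this catalyst), and no stereocentre is formed.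

Step 9
Reactants: 19 saturated acetal alcohol; 20 7-hydroxy-2H-chromen-2-one (umbelliferone)
Product: 21 7-({(1S,6R)-6-[2-(1,3-dioxolan-2-yl)ethyl]-6-methyl-5-(propan-2-ylidene)-2-[(trimethylsilyl)methyl]cyclohex-2-en-1-yl}methoxy)-2H-chromen-2-one
Conditions: PPh3, DIAD, THF, 0 °C → rt
Reagents that add atoms: none
Why: Mitsunobu etherification of the primary C11 alcohol with the acidic phenol (pKa about 8) forms the aryl ether at a CH2 carbon, so no stereocentre is affected and the coumarin enters intact.

Step 10
Reactants: 21 aryl ether acetal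
Product: 22 3-[(1R,2R)-1-methyl-3-methylidene-2-{[(2-oxo-2H-chromen-7-yl)oxy]methyl}-6-(propan-2-ylidene)cyclohexyl]propanal
Conditions: TsOH·H2O (0.3 equiv), acetone/H2O (10:1), 45 °C
Reagents that add atoms: water, O
Why: acid-catalysed acetal hydrolysis unmasks the C3 aldehyde and, in the same pot, protodesilylation of the allylsilane (protonation at C7, loss of silicon from C12, the known way to turn 2-(silylmethyl)diene adducts into methylenecyclohexanes) moves the alkene to the exocyclic C8=C12 position.

Step 11
Reactants: 22 aldehyde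
Product: 23 7-{[(1R,8aR)-6-hydroxy-5,5,8a-trimethyl-2-methylidene-1,2,3,5,6,7,8,8a-octahydronaphthalen-1-yl]methoxy}-2H-chromen-2-one (both C3 epimers in drimane numbering)
Conditions: Me2AlCl (2.5 equiv), CH2Cl2, −78 → −20 °C; aq. HCl
Reagents that add atoms: none
Why: Lewis-acid-promoted intramolecular carbonyl-ene reaction in which the aldehyde carbon bonds to C4 of the strained tetrasubstituted C5=C4 alkene (fused six-membered ring A, favoured over the bridged rings that attack at the C8 methylene would give, and over closure at C5, which would create two adjacent quaternary carbons) while hydrogen is taken from C6, so that the gem-dimethyl carbon C4 and the C5=C6 alkene arise together; the C3 configuration is not relied on here and is set in step 13.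

Step 12
Reactants: 23 alcohol (epimers)
Product: 24 7-{[(1R,8aR)-5,5,8a-trimethyl-2-methylidene-6-oxo-1,2,3,5,6,7,8,8a-octahydronaphthalen-1-yl]methoxy}-2H-chromen-2-one
Conditions: Dess–Martin periodinane (1.3 equiv), CH2Cl2, rt
Reagents that add atoms: none
Why: Dess–Martin oxidation converges both C3 epimers into one β,γ-unsaturated ketone, which cannot move into conjugation because C4 is quaternary.

Step 13
Reactants: 24 ketone
Product: 25 7-{[(1R,6S,8aR)-6-hydroxy-5,5,8a-trimethyl-2-methylidene-1,2,3,5,6,7,8,8a-octahydronaphthalen-1-yl]methoxy}-2H-chromen-2-one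
Conditions: NaBH4, CeCl3·7H2O, MeOH, −40 °C
Reagents that add atoms: none
Why: Luche reduction in which hydride should add to the C3 ketone from the α face, anti to the axial C10 methyl and the 4β methyl groups, giving the equatorial 3β (3S) alcohol as is known for 4,4-dimethyl-Δ5-3-ketones, while the low temperature spares the coumarin lactone.

Step 14
Reactants: 25 3β-alcohol; 26 3-hydroxy-3-methylbutanoic acid
Product: 27 (2S,4aR,5R)-1,1,4a-trimethyl-6-methylidene-5-{[(2-oxo-2H-chromen-7-yl)oxy]methyl}-1,2,3,4,4a,5,6,7-octahydronaphthalen-2-yl 3-hydroxy-3-methylbutanoate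
Conditions: DCC (1.5 equiv), DMAP (0.2 equiv), CH2Cl2, 0 °C → rt
Reagents that add atoms: none
Why: Steglich esterification acylates the secondary 3β-alcohol, the tertiary hydroxyl group of the acid being too hindered to compete, and no stereocentre is touched.

**Compound list**

1 | prop-2-yn-1-ol | C#CCO | starting material
2 | bromoethene | C=CBr | starting material
3 | pent-4-en-2-yn-1-ol | C=CC#CCO | intermediate
4 | sodium 3-ethenyl-2,2-bis(2-methoxyethoxy)-2,5-dihydro-1,2-oxaluminol-2-uide (cyclic alkenylalanate) | C=CC1=CCO[Al-]1(OCCOC)OCCOC.[Na+] | intermediate (not isolated)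
5 | (2Z)-3-iodopenta-2,4-dien-1-ol | OC/C=C(\I)C=C | intermediate
6 | (2Z)-3-[(trimethylsilyl)methyl]penta-2,4-dien-1-ol | OC/C=C(\C[Si](C)(C)C)C=C | intermediate
7 | ethyl 2-(triphenyl-λ5-phosphanylidene)propanoate | CCOC(=O)C(C)=P(c1ccccc1)(c1ccccc1)c1ccccc1 | starting material
8 | 2-methylpropanoyl chloride | CC(C)C(Cl)=O | starting material
9 | dimethylketene | CC(C)=C=O | intermediate (not isolated)
10 | ethyl 2,4-dimethylpenta-2,3-dienoate | CCOC(=O)C(C)=C=C(C)C | intermediate
11 | bromomagnesium (2Z)-3-[(trimethylsilyl)methyl]penta-2,4-dien-1-olate | Br[Mg]OC/C=C(\C[Si](C)(C)C)C=C | intermediate (not isolated)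
12 | bromomagnesium alkoxide of ethyl (1R,2S)-2-(hydroxymethyl)-1-methyl-6-(propan-2-ylidene)-3-[(trimethylsilyl)methyl]cyclohex-3-ene-1-carboxylate | C[Si](C)(C)CC1=CCC(=C(C)C)[C@](C)(C(=O)OCC)[C@@H]1CO[Mg]Br | intermediate (not isolated)
13 | (3aS,7aR)-7a-methyl-7-(propan-2-ylidene)-4-[(trimethylsilyl)methyl]-3a,6,7,7a-tetrahydro-2-benzofuran-1(3H)-one | C[Si](C)(C)CC1=CCC(=C(C)C)[C@]2(C)C(=O)OC[C@H]12 | intermediate
14 | (3aS,7aR)-7a-methyl-7-(propan-2-ylidene)-4-[(trimethylsilyl)methyl]-1,3,3a,6,7,7a-hexahydro-2-benzofuran-1-ol (C1 epimers) | C[Si](C)(C)CC1=CCC(=C(C)C)[C@]2(C)C(O)OC[C@H]12 | intermediate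
15 | (1,3-dioxolan-2-ylmethyl)triphenylphosphonium bromide | [Br-].C(C1OCCO1)[P+](c1ccccc1)(c1ccccc1)c1ccccc1 | starting material
16 | (1,3-dioxolan-2-ylmethylidene)triphenyl-λ5-phosphane | C(=P(c1ccccc1)(c1ccccc1)c1ccccc1)C1OCCO1 | intermediate (not isolated)
17 | (1R,2S)-2-(hydroxymethyl)-1-methyl-6-(propan-2-ylidene)-3-[(trimethylsilyl)methyl]cyclohex-3-ene-1-carbaldehyde | C[Si](C)(C)CC1=CCC(=C(C)C)[C@](C)(C=O)[C@@H]1CO | intermediate (not isolated)
18 | {(1S,6R)-6-[2-(1,3-dioxolan-2-yl)ethenyl]-6-methyl-5-(propan-2-ylidene)-2-[(trimethylsilyl)methyl]cyclohex-2-en-1-yl}methanol (Z and E) | C[Si](C)(C)CC1=CCC(=C(C)C)[C@](C)(C=CC2OCCO2)[C@@H]1CO | intermediate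
19 | {(1S,6R)-6-[2-(1,3-dioxolan-2-yl)ethyl]-6-methyl-5-(propan-2-ylidene)-2-[(trimethylsilyl)methyl]cyclohex-2-en-1-yl}methanol | C[Si](C)(C)CC1=CCC(=C(C)C)[C@](C)(CCC2OCCO2)[C@@H]1CO | intermediate
20 | 7-hydroxy-2H-chromen-2-one (umbelliferone) | Oc1ccc2ccc(=O)oc2c1 | starting material
21 | 7-({(1S,6R)-6-[2-(1,3-dioxolan-2-yl)ethyl]-6-methyl-5-(propan-2-ylidene)-2-[(trimethylsilyl)methyl]cyclohex-2-en-1-yl}methoxy)-2H-chromen-2-one | C[Si](C)(C)CC1=CCC(=C(C)C)[C@](C)(CCC2OCCO2)[C@@H]1COc1ccc2ccc(=O)oc2c1 | intermediate
22 | 3-[(1R,2R)-1-methyl-3-methylidene-2-{[(2-oxo-2H-chromen-7-yl)oxy]methyl}-6-(propan-2-ylidene)cyclohexyl]propanal | C=C1CCC(=C(C)C)[C@](C)(CCC=O)[C@@H]1COc1ccc2ccc(=O)oc2c1 | intermediate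
23 | 7-{[(1R,8aR)-6-hydroxy-5,5,8a-trimethyl-2-methylidene-1,2,3,5,6,7,8,8a-octahydronaphthalen-1-yl]methoxy}-2H-chromen-2-one (C6 epimers) | C=C1CC=C2C(C)(C)C(O)CC[C@]2(C)[C@@H]1COc1ccc2ccc(=O)oc2c1 | intermediate
24 | 7-{[(1R,8aR)-5,5,8a-trimethyl-2-methylidene-6-oxo-1,2,3,5,6,7,8,8a-octahydronaphthalen-1-yl]methoxy}-2H-chromen-2-one | C=C1CC=C2C(C)(C)C(=O)CC[C@]2(C)[C@@H]1COc1ccc2ccc(=O)oc2c1 | intermediate
25 | 7-{[(1R,6S,8aR)-6-hydroxy-5,5,8a-trimethyl-2-methylidene-1,2,3,5,6,7,8,8a-octahydronaphthalen-1-yl]methoxy}-2H-chromen-2-one | C=C1CC=C2C(C)(C)[C@@H](O)CC[C@]2(C)[C@@H]1COc1ccc2ccc(=O)oc2c1 | intermediate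
26 | 3-hydroxy-3-methylbutanoic acid | CC(C)(O)CC(O)=O | starting material
27 | (2S,4aR,5R)-1,1,4a-trimethyl-6-methylidene-5-{[(2-oxo-2H-chromen-7-yl)oxy]methyl}-1,2,3,4,4a,5,6,7-octahydronaphthalen-2-yl 3-hydroxy-3-methylbutanoate | C=C1CC=C2C(C)(C)[C@@H](OC(=O)CC(C)(C)O)CC[C@]2(C)[C@@H]1COc1ccc2ccc(=O)oc2c1 | target

**Step count and risks**

Total step count: 14. Longest linear sequence: 13 steps (steps 1–3 and 5–14, from prop-2-yn-1-ol); step 4 is the one-step side branch.

Steps most likely to fail:

1. Step 5 (Proposed new method). The tetrasubstituted allenoate may react too slowly on the template, the alkoxide may instead add to the allene in an oxa-Michael sense, or facial discrimination by the ligand may be poor.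

2. Step 11. The Lewis-acid step may stall or be diverted by closure at the wrong alkene carbon (C5, five-membered ring), by an ene reaction at the C8=C12 methylene, or by chloride capture or skeletal rearrangement at C5. Fallback, setting out from 22: Pinnick oxidation (NaClO2, NaH2PO4, 2-methylbut-2-ene) would give 3-[(1R,2R)-1-methyl-3-methylidene-2-{[(2-oxo-2H-chromen-7-yl)oxy]methyl}-6-(propan-2-ylidene)cyclohexyl]propanoic acid F1. Oxalyl chloride would convert F1 into the corresponding propanoyl chloride F2. Acylation of the C5=C4 alkene promoted by SnCl4 (CH2Cl2, −78 °C, 2,6-di-tert-butylpyridine as proton trap), with closure at C4 and loss of the C6 proton, would give ketone 24 directly. The route is rejoined at 24, and 23 and step 12 are bypassed.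

3. Step 14. Acylation of the neopentyl-type 3β-alcohol may be sluggish, and the activated β-hydroxy acid may dehydrate to the 3-methylbut-2-enoyl derivative. Fallback, setting out from 25: acylation with bromoacetyl bromide and pyridine (CH2Cl2, 0 °C) would give (2S,4aR,5R)-1,1,4a-trimethyl-6-methylidene-5-{[(2-oxo-2H-chromen-7-yl)oxy]methyl}-1,2,3,4,4a,5,6,7-octahydronaphthalen-2-yl bromoacetate F3. A Reformatsky reaction of F3 with zinc dust and acetone (THF, reflux) would build the tertiary alcohol and arrive at the target 27.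

Further compounds
F1 | step 11 | 3-[(1R,2R)-1-methyl-3-methylidene-2-{[(2-oxo-2H-chromen-7-yl)oxy]methyl}-6-(propan-2-ylidene)cyclohexyl]propanoic acid | C=C1CCC(=C(C)C)[C@](C)(CCC(O)=O)[C@@H]1COc1ccc2ccc(=O)oc2c1
F2 | step 11 | 3-[(1R,2R)-1-methyl-3-methylidene-2-{[(2-oxo-2H-chromen-7-yl)oxy]methyl}-6-(propan-2-ylidene)cyclohexyl]propanoyl chloride | C=C1CCC(=C(C)C)[C@](C)(CCC(Cl)=O)[C@@H]1COc1ccc2ccc(=O)oc2c1
F3 | step 14 | (2S,4aR,5R)-1,1,4a-trimethyl-6-methylidene-5-{[(2-oxo-2H-chromen-7-yl)oxy]methyl}-1,2,3,4,4a,5,6,7-octahydronaphthalen-2-yl bromoacetate | C=C1CC=C2C(C)(C)[C@@H](OC(=O)CBr)CC[C@]2(C)[C@@H]1COc1ccc2ccc(=O)oc2c1
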